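## The problem

Target 25 is a p-terphenyl whose central ring B is hexasubstituted: two para carbons carry the 4-hydroxyphenyl rings and the other four carbons all carry oxygen, three of them esterified by the same (2Z,4S,5S)-4,5-epoxyhex-2-enoyl group and one left as a free phenol. Because the four oxygen-bearing positions are related by the symmetry of the ring, any triester is the target; the task is to attach exactly three acyl groups while the fourth ring-B oxygen and both outer phenols stay free. The six stereocentres are three identical trans-epoxide pairs, remote from one another and unable to control one another, so they must come from one enantiopure building block, and because three copies are attached, any minor enantiomer of it reappears as diastereomeric triesters. The side chain combines a Z-enoate (isomerised by reversible conjugate addition), a vinyl epoxide (opened by acid, soft nucleophiles and zerovalent palladium) and an aryl ester (cleaved or transferred by base), and the free acid can open its own epoxide through the cis carboxyl group. A ring B with several free hydroxyls is a leuco-hydroquinone that air oxidises to the quinone. The feature that makes the key step possible lies in the outer rings: each is bound to ring B through one carbon, here called C1', and has its only oxygen on the para carbon C4' (C1' to C6' denote outer-ring atoms in the discussion, whereas the systematic names use terphenyl locants, in which the primed numbers belong to ring B). That para relation is what a 4-arylcyclohex-2-enone gives on dehydrogenation, and such an enone is the Michael–aldol product of an arylacetaldehyde (C1' and C2') and methyl vinyl ketone (C3' to C6'). Ring B has its two carbon substituents para to each other and each ortho to oxygen, which is the pattern a double aromatic Claisen rearrangement of a hydroquinone bis(allyl ether) delivers.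

## Retrosynthesis

**25 from 24.** The last cut is at three O–Si bonds. The outer phenols are less hindered than the ring-B hydroxyls and would be acylated first, and the fourth ring-B oxygen must also be masked, so all three carry the same silyl group. The skeleton of 24 is no simpler, but it tolerates acylation conditions. The forward step must remove three aryl silyl ethers with buffered fluoride without touching aryl esters or epoxides.

**24 from 22 and 21.** Three ester C–O bonds are cut. The neighbouring cut, acylating a ring-B tetraol three times out of four, would be a statistical partial acylation with the most valuable material of the route. Triol 22 has exactly three free hydroxyls, so the acylation is exhaustive and consumes three molecules of 21. Since the ring-B oxygens are equivalent, it does not matter which of them carries silicon, and silyl or acyl migration between neighbours is degenerate. The precursors are an achiral triol and the potassium carboxylate 21, which holds all stereochemistry. The forward step must activate the carboxylate without passing through the free acid, avoid Z to E isomerisation and exclude air.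

**21 from 20, 18, 19, 17 and 16.** The C2=C3 bond is cut by a Z-selective phosphonate olefination of epoxy aldehyde 18 with 19, and the epoxide C–O bonds by catalytic asymmetric epoxidation of 16. An ordinary stabilised ylide would give the E isomer, and an alkyne reduction would be longer. This path reaches the whole side chain in four steps from a C4 alcohol. The epoxidation must deliver the (2S,3S) alcohol 17, whose two centres become C4 and C5 unchanged.

**22 from 15 and 14.** Three benzyl C–O bonds and the two outer O–Si bonds are cut. Benzyl is chosen for the three ring-B oxygens that will be acylated because hydrogenolysis is neutral, leaves aryl silyl ethers intact and gives ring B directly at the leuco oxidation level. Methyl ethers would need a Lewis-acidic cleavage that also removes silicon and erases the three-plus-one pattern, followed by a detour through the quinone. Compound 14 carries the three-plus-one pattern on ring B and two free outer phenols.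

**14 from 13.** No skeletal bond is cut. The two outer phenols are written at the oxidation level of 4-arylcyclohex-2-enones. This trades two aromatic rings for two enones that an annulation can build. The forward step is a double dehydrogenation that must spare benzyl and silyl ethers.

**13 from 9 and 10 (key disconnection).** In each outer ring the C1'–C6' and C2'–C3' bonds are cut, leading to dialdehyde 9 and two molecules of 10. The neighbouring cut at the two aryl–aryl bonds would need a tetraoxygenated 1,4-dimetallated or dihalogenated ring B and two couplings at carbons flanked by two ortho oxygens each. Here the bond from ring B to C1' already exists as the aryl–CH2 bond of each arm. Both outer rings disappear, leaving one benzene with two C2 arms. The forward step is a twofold Michael–aldol sequence that must stop at one addition per arm.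

**9 from 8, 7 and 6.** The aldehydes come from oxidative cleavage of two allyl groups. Before that, the silyl ether and one benzyl ether are removed retrosynthetically to reach the symmetric hydroquinone 6. The three-plus-one pattern is set here, by monobenzylation of 6 to 7 and silylation to 8. The monobenzylation is statistical, but it is done on cheap material with recovery of 6, not at the end of the route.

**6 from 5, 2, 3 and 1.** The two aryl–allyl bonds are cut by a double aromatic Claisen rearrangement of 5. Each allyloxy group has exactly one free ortho position, so both arms go to the only unsubstituted carbons of ring B without halogen or metal. Compound 5 comes from quinone 2 by reduction and twofold O-allylation with two molecules of 3, and 2 from commercial 1 by acid-catalysed etherification.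

## Roads not taken

**Alternative 1:** This road concerns the side chain only. Methyl (2Z,4S,5S)-4,5-epoxyhex-2-enoate A1 (the same compound as 20) is cut at its C5–O bond and traced to the butenolide mesylate A2, itself derived from D-glucono-1,5-lactone A3. In the forward key step, carbonate in methanol opens the lactone to the methyl ester, and the freed C4 alkoxide displaces the C5 mesylate with inversion to close the trans-epoxide.

- Merits: the Z geometry is inherited from the ring and cannot be wrong, and the stereocentres come from the chiral pool in full enantiopurity. That matters here because three copies are attached. In both respects this road is better than the chosen one.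
- Weak points: reaching A2 from A3 needs deoxygenation at C2, C3 and C6 and a selective sulfonylation, so the sequence is several times longer than the three steps from 16 to 20. It also leaves the terphenyl core and the three-of-four acylation unaddressed.
- Comparison: the chosen plan sets brevity and a catalytic source of chirality against it, and accepts that minor diastereomers of 24 may have to be removed by chromatography.

**Alternative 2:** Here ring B itself is made. The cyclobutenone A4 and the siloxyalkyne A5 are heated together. The derived vinylketene adds to the alkyne and the resulting dienylketene closes by electrocyclisation to the hexasubstituted phenol A6.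

- Merits: the step is convergent, both aryl–aryl bonds arrive with the partners, and the four ring-B oxygens emerge chemically distinct (hydroxyl, two different silyl ethers, methyl ether). No statistical step is needed, and in this respect the road is better than the chosen plan.
- Weak points: A4 is a densely functionalised four-membered ring that needs its own multistep synthesis. A6 also carries three methyl ethers (two on the outer rings, one on ring B) whose cleavage requires conditions that strip or scramble the silyl ethers, so the differentiation is hard to use.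
- Comparison: the chosen plan is linear and has one statistical monoprotection. It sets against this cheap symmetric starting materials, no strained intermediates, and a benzyl/silyl pattern that is removed under neutral conditions in exactly the order the endgame needs.

**Alternative 3:** The epoxides are introduced last. The tris[(2Z,4E)-hexa-2,4-dienoate] A7 is epoxidised at its three distal C4=C5 bonds by the dioxirane formed from KHSO5 and a carbohydrate-derived chiral ketone in whichever enantiomeric form delivers the (4S,5S) epoxides. This gives the tri-silyl ether A8, identical with 24.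

- Merits: the labile epoxy acid is never handled. Only the robust (2Z,4E)-hexa-2,4-dienoic acid A9 is coupled, and all six stereocentres are set by one catalytic operation. On the handling of the side chain this road is better than the chosen plan.
- Weak points: the dioxirane cycle runs in aqueous carbonate buffer at high pH, where aryl esters of an electron-poor phenol are at risk of hydrolysis. Three independent epoxidations multiply any facial error into diastereomers that differ only at remote centres. A9 is not the commercial isomer and needs its own Z-selective synthesis.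
- Comparison: the chosen plan sets the stereocentres on a four-carbon alcohol, where purity can be checked before use, and never exposes the triester to aqueous base. It pays for this with the care needed to activate 21 without isomerisation.

Key step: step 7

## Route

Assumption: (E)-but-2-en-1-ol is used as the pure E isomer; because the four ring-B oxygens are equivalent, the silyl ether (and later the free hydroxyl) is written at position 6' of the terphenyl name for naming only.

Stoichiometry: where a step builds more than one molecule of the same compound into its product, the first molecule stands on the Reactants line or as the first reagent entry, and every further molecule has its own entry under "Reagents that add atoms".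

Step 1
Reactants: 1 2,5-dihydroxy-1,4-benzoquinone
Product: 2 2,5-bis(benzyloxy)-1,4-benzoquinone
Conditions: BnOH (excess), BF3·OEt2 (cat.), ClCH2CH2Cl, 60 °C
Reagents that add atoms: benzyl alcohol, OCc1ccccc1; benzyl alcohol (second molecule), OCc1ccccc1
Why: The hydroxyquinone is a vinylogous acid and both of its hydroxyls are etherified by the alcohol under acid catalysis in the manner of a Fischer esterification, giving a bis(vinylogous ester); a non-aromatic solvent is used so that no arene is available for benzylation.

Step 2
Reactants: 2 2,5-bis(benzyloxy)-1,4-benzoquinone; 3 allyl bromide (2.5 equiv)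
Product: 5 1,4-bis(allyloxy)-2,5-bis(benzyloxy)benzene, via 2,5-bis(benzyloxy)benzene-1,4-diol 4 (not isolated)
Conditions: Na2S2O4, EtOAc/H2O, rt; organic phase concentrated under Ar; then allyl bromide (2.5 equiv), K2CO3, DMF, 50 °C
Reagents that add atoms: allyl bromide (second molecule of 3), C=CCBr
Why: Dithionite reduction of the quinone followed by twofold Williamson etherification of the air-sensitive hydroquinone without isolation is a standard reductive alkylation; each of the two phenoxides takes up one molecule of allyl bromide.

Step 3
Reactants: 5 1,4-bis(allyloxy)-2,5-bis(benzyloxy)benzene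
Product: 6 3,6-diallyl-2,5-bis(benzyloxy)benzene-1,4-diol
Conditions: PhNEt2, 200 °C, Ar
Reagents that add atoms: none
Why: Double aromatic Claisen rearrangement; each allyloxy group has one free ortho carbon (the other bears benzyloxy and the para carbon bears oxygen), so both allyl groups land on the only unsubstituted ring positions and tautomerisation restores the hydroquinone.

Step 4
Reactants: 6 3,6-diallyl-2,5-bis(benzyloxy)benzene-1,4-diol
Product: 7 3,6-diallyl-2,4,5-tris(benzyloxy)phenol
Conditions: BnBr (0.9 equiv), K2CO3, acetone, rt, Ar
Reagents that add atoms: benzyl bromide, BrCc1ccccc1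
Why: Williamson monoetherification of a symmetric hydroquinone whose two hydroxyls are equivalent, so either gives 7; the outcome is statistical, the alkylating agent is kept limiting, and unreacted 6 should be recovered and recycled.

Step 5
Reactants: 7 3,6-diallyl-2,4,5-tris(benzyloxy)phenol
Product: 8 tert-butyl[3,6-diallyl-2,4,5-tris(benzyloxy)phenoxy]dimethylsilane
Conditions: TBSOTf, 2,6-lutidine, CH2Cl2, 0 °C
Reagents that add atoms: tert-butyldimethylsilyl trifluoromethanesulfonate, CC(C)(C)[Si](C)(C)OS(=O)(=O)C(F)(F)F
Why: Silylation of a phenol flanked by two ortho substituents needs the silyl triflate; the resulting doubly ortho-shielded aryl silyl ether should be robust toward the amine, buffered acid and hydrogenolysis steps ahead.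

Step 6
Reactants: 8 tert-butyl[3,6-diallyl-2,4,5-tris(benzyloxy)phenoxy]dimethylsilane
Product: 9 2,2'-[2,3,5-tris(benzyloxy)-6-(tert-butyldimethylsilyloxy)-1,4-phenylene]diacetaldehyde
Conditions: OsO4 (cat.), NaIO4, 2,6-lutidine, dioxane/H2O, rt; used crude
Reagents that add atoms: sodium periodate (oxygen delivered through catalytic OsO4), [Na+].[O-]I(=O)(=O)=O
Why: Lemieux–Johnson cleavage of both terminal alkenes; 2,6-lutidine suppresses over-oxidation, and the enolisable dialdehyde is carried on without chromatography.

Step 7
Reactants: 9 2,2'-[2,3,5-tris(benzyloxy)-6-(tert-butyldimethylsilyloxy)-1,4-phenylene]diacetaldehyde; 10 methyl vinyl ketone (2.4 equiv)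
Product: 13 4,4'-[2,3,5-tris(benzyloxy)-6-(tert-butyldimethylsilyloxy)-1,4-phenylene]bis(cyclohex-2-en-1-one) as a mixture of stereoisomers, via bis(pyrrolidine enamine) 11 (not isolated), via bis(5-oxohexanal) 12 (not isolated)
Conditions: pyrrolidine, 4 Å MS, PhMe, rt, then evaporation of excess amine; methyl vinyl ketone (2.4 equiv), MeCN, 0 °C to rt; AcOH/NaOAc/H2O, 70 °C
Reagents that add atoms: methyl vinyl ketone (second molecule of 10), CC(=O)C=C
Why: Condensation of both aldehyde groups with pyrrolidine gives the conjugated bis-enamine 11, whose nucleophilic carbon is the benzylic one; its conjugate addition to methyl vinyl ketone (enamine Michael reaction, one molecule of 10 per arm) forms the C1'–C6' bond of each future ring and, after hydrolysis, the 1,5-keto aldehyde 12. In the warm acetate buffer the methyl ketone enolises (or forms its enamine) toward the methyl group and adds to the aldehyde carbon, and loss of water gives the conjugated enone, forming C2'–C3'. The closest known reaction type is the enamine variant of the Robinson annulation by which α-aryl aldehydes and methyl vinyl ketone give 4-arylcyclohex-2-enones. Each of the two rings closes in the same 6-(enolendo)-exo-trig aldol mode; closure from the methylene side of the ketone would need a four-membered ring and does not compete. The two new stereocentres (C4 of each enone, the later C1') arise without control, which is harmless because both become sp2 carbons in step 8. The selectivity needed is one Michael addition per arm and none at a second α-position: the two ortho substituents that flank each arm shield the tertiary benzylic carbon of the mono-adduct against a second addition, and excess pyrrolidine is removed before 10 is added so that it cannot consume the enone. The para relation between the bond to ring B and the future oxygen is fixed by connectivity, since the benzylic carbon becomes C4 of the enone. Benzyl and silyl ethers meet only a secondary amine and buffered acetic acid.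

Step 8
Reactants: 13 4,4'-[2,3,5-tris(benzyloxy)-6-(tert-butyldimethylsilyloxy)-1,4-phenylene]bis(cyclohex-2-en-1-one)
Product: 14 2',3',5'-tris(benzyloxy)-6'-(tert-butyldimethylsilyloxy)-[1,1':4',1''-terphenyl]-4,4''-diol
Conditions: Pd(OCOCF3)2 (10 mol %), 2-(dimethylamino)pyridine, TsOH·H2O (cat.), O2 (1 atm), DMSO, 80 °C
Reagents that add atoms: none
Why: Aerobic dehydrogenation catalysed by divalent palladium: α-palladation of each enone and β-hydride elimination give the cross-conjugated dienone, which tautomerises to the phenol and erases both stereocentres; no hydrogen iodide or hydrogen-transfer conditions arise that would threaten benzyl or silyl ethers.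

Step 9
Reactants: 14 2',3',5'-tris(benzyloxy)-6'-(tert-butyldimethylsilyloxy)-[1,1':4',1''-terphenyl]-4,4''-diol
Product: 15 2',3',5'-tris(benzyloxy)-4,4'',6'-tris(tert-butyldimethylsilyloxy)-1,1':4',1''-terphenyl
Conditions: TBSCl (2.5 equiv), imidazole, DMF, rt
Reagents that add atoms: tert-butyldimethylsilyl chloride, CC(C)(C)[Si](C)(C)Cl; tert-butyldimethylsilyl chloride (second molecule), CC(C)(C)[Si](C)(C)Cl
Why: Standard silylation of two unhindered phenols; all three oxygens that must be free in the target now carry the same fluoride-labile group.

Step 10
Reactants: 16 (E)-but-2-en-1-ol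
Product: 17 (2S,3S)-2,3-epoxybutan-1-ol [(2S,3S)-3-methyloxiran-2-yl]methanol
Conditions: Ti(OiPr)4 (cat.), L-(+)-diisopropyl tartrate (cat.), t-BuOOH, 4 Å MS, CH2Cl2, −20 °C
Reagents that add atoms: tert-butyl hydroperoxide, CC(C)(C)OO
Why: Sharpless asymmetric epoxidation; with the L-(+)-tartrate ester, E-2-alkenols give the (2S,3S) epoxy alcohols, and the E geometry of 16 translates into the trans-epoxide, so both stereocentres of the side chain are set here.

Step 11
Reactants: 17 (2S,3S)-2,3-epoxybutan-1-ol
Product: 18 (2R,3S)-2,3-epoxybutanal (descriptor at C2 changes by priority only)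
Conditions: (COCl)2, DMSO, Et3N, CH2Cl2, −78 °C; solution used directly
Reagents that add atoms: none
Why: Swern oxidation of an epoxy alcohol at low temperature; the α-centre on the oxirane does not epimerise, and the volatile aldehyde is used as a cold solution.

Step 12
Reactants: 18 (2R,3S)-2,3-epoxybutanal; 19 methyl bis(2,2,2-trifluoroethyl)phosphonoacetate
Product: 20 methyl (2Z,4S,5S)-4,5-epoxyhex-2-enoate
Conditions: KN(SiMe3)2, 18-crown-6, THF, −78 °C
Reagents that add atoms: none
Why: Still–Gennari olefination; the electron-poor phosphonate under dissociating conditions eliminates rapidly from the kinetically formed adduct and should give the Z-enoate, with the epoxide centres untouched.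

Step 13
Reactants: 20 methyl (2Z,4S,5S)-4,5-epoxyhex-2-enoate
Product: 21 potassium (2Z,4S,5S)-4,5-epoxyhex-2-enoate
Conditions: KOSiMe3 (1.0 equiv), Et2O, 0 °C to rt; salt collected by filtration
Reagents that add atoms: potassium trimethylsilanolate, C[Si](C)(C)[O-].[K+]
Why: Anhydrous silanolate cleavage of a methyl ester gives the carboxylate salt directly; the free acid is never formed, which avoids opening of the epoxide by the cis carboxyl group.

Step 14
Reactants: 15 2',3',5'-tris(benzyloxy)-4,4'',6'-tris(tert-butyldimethylsilyloxy)-1,1':4',1''-terphenyl
Product: 22 4,4'',6'-tris(tert-butyldimethylsilyloxy)-[1,1':4',1''-terphenyl]-2',3',5'-triol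
Conditions: H2 (1 atm), 10% Pd/C, EtOAc, rt; filtered under Ar and used at once
Reagents that add atoms: none
Why: Hydrogenolysis of three aryl benzyl ethers in a non-protic solvent leaves aryl silyl ethers intact and gives ring B at the leuco oxidation level with exactly three free hydroxyls; any silyl shift between neighbouring oxygens is degenerate.

Step 15
Reactants: 22 4,4'',6'-tris(tert-butyldimethylsilyloxy)-[1,1':4',1''-terphenyl]-2',3',5'-triol; 21 potassium (2Z,4S,5S)-4,5-epoxyhex-2-enoate (4.5 equiv)
Product: 24 4,4'',6'-tris(tert-butyldimethylsilyloxy)-[1,1':4',1''-terphenyl]-2',3',5'-triyl tris[(2Z,4S,5S)-4,5-epoxyhex-2-enoate], via mixed 2,4,6-trichlorobenzoic anhydride 23 (not isolated)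
Conditions: 21 (4.5 equiv), 2,4,6-Cl3C6H2COCl (4.5 equiv), 18-crown-6 (cat.), THF, 0 °C; then 22, Et3N, DMAP (cat.), PhMe/THF, 0 °C, Ar
Reagents that add atoms: potassium (2Z,4S,5S)-4,5-epoxyhex-2-enoate (second molecule of 21), C[C@@H]1O[C@H]1/C=C\C(=O)[O-].[K+]; potassium (2Z,4S,5S)-4,5-epoxyhex-2-enoate (third molecule of 21), C[C@@H]1O[C@H]1/C=C\C(=O)[O-].[K+]
Why: Yamaguchi esterification; the carboxylate is converted to the mixed anhydride 23, which DMAP attacks at the unhindered enoyl carbonyl, and each of the three phenols takes up one acyl group from one molecule of 21, so the acylation is exhaustive and no count selectivity is needed. Low temperature and little DMAP limit Z to E isomerisation, and the stereocentres are not involved.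

Step 16
Reactants: 24 4,4'',6'-tris(tert-butyldimethylsilyloxy)-[1,1':4',1''-terphenyl]-2',3',5'-triyl tris[(2Z,4S,5S)-4,5-epoxyhex-2-enoate]
Product: 25 4,4'',6'-trihydroxy-[1,1':4',1''-terphenyl]-2',3',5'-triyl tris[(2Z,4S,5S)-4,5-epoxyhex-2-enoate] (the target; side chain also named (2Z)-3-[(2S,3S)-3-methyloxiran-2-yl]prop-2-enoyl)
Conditions: Bu4NF, AcOH (1:1), THF, 0 °C
Reagents that add atoms: none
Why: Aryl silyl ethers are cleaved by fluoride within minutes at 0 °C, and the acetic acid buffer keeps the liberated phenols protonated so that esters and epoxides should survive; acyl migration to the freed ring-B oxygen would be degenerate.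

## Compound list

1 | 2,5-dihydroxy-1,4-benzoquinone | OC1=CC(=O)C(O)=CC1=O | starting material
2 | 2,5-bis(benzyloxy)-1,4-benzoquinone | O=C1C=C(OCc2ccccc2)C(=O)C=C1OCc1ccccc1 | intermediate
3 | allyl bromide | C=CCBr | starting material
4 | 2,5-bis(benzyloxy)benzene-1,4-diol (not isolated) | Oc1cc(OCc2ccccc2)c(O)cc1OCc1ccccc1 | intermediate
5 | 1,4-bis(allyloxy)-2,5-bis(benzyloxy)benzene | C=CCOc1cc(OCc2ccccc2)c(OCC=C)cc1OCc1ccccc1 | intermediate
6 | 3,6-diallyl-2,5-bis(benzyloxy)benzene-1,4-diol | C=CCc1c(O)c(OCc2ccccc2)c(CC=C)c(O)c1OCc1ccccc1 | intermediate
7 | 3,6-diallyl-2,4,5-tris(benzyloxy)phenol | C=CCc1c(O)c(OCc2ccccc2)c(CC=C)c(OCc2ccccc2)c1OCc1ccccc1 | intermediate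
8 | tert-butyl[3,6-diallyl-2,4,5-tris(benzyloxy)phenoxy]dimethylsilane | C=CCc1c(O[Si](C)(C)C(C)(C)C)c(OCc2ccccc2)c(CC=C)c(OCc2ccccc2)c1OCc1ccccc1 | intermediate
9 | 2,2'-[2,3,5-tris(benzyloxy)-6-(tert-butyldimethylsilyloxy)-1,4-phenylene]diacetaldehyde | O=CCc1c(O[Si](C)(C)C(C)(C)C)c(OCc2ccccc2)c(CC=O)c(OCc2ccccc2)c1OCc1ccccc1 | intermediate
10 | methyl vinyl ketone | CC(=O)C=C | starting material
11 | 1,1'-{[2,3,5-tris(benzyloxy)-6-(tert-butyldimethylsilyloxy)-1,4-phenylene]bis[(E)-ethene-2,1-diyl]}dipyrrolidine (not isolated) | C1CCN(C1)/C=C/c1c(O[Si](C)(C)C(C)(C)C)c(OCc2ccccc2)c(/C=C/N2CCCC2)c(OCc2ccccc2)c1OCc1ccccc1 | intermediate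
12 | 2,2'-[2,3,5-tris(benzyloxy)-6-(tert-butyldimethylsilyloxy)-1,4-phenylene]bis(5-oxohexanal) (stereoisomer mixture, not isolated) | CC(=O)CCC(C=O)c1c(O[Si](C)(C)C(C)(C)C)c(OCc2ccccc2)c(C(C=O)CCC(C)=O)c(OCc2ccccc2)c1OCc1ccccc1 | intermediate
13 | 4,4'-[2,3,5-tris(benzyloxy)-6-(tert-butyldimethylsilyloxy)-1,4-phenylene]bis(cyclohex-2-en-1-one) (stereoisomer mixture) | O=C1C=CC(CC1)c1c(O[Si](C)(C)C(C)(C)C)c(OCc2ccccc2)c(C2C=CC(=O)CC2)c(OCc2ccccc2)c1OCc1ccccc1 | intermediate
14 | 2',3',5'-tris(benzyloxy)-6'-(tert-butyldimethylsilyloxy)-[1,1':4',1''-terphenyl]-4,4''-diol | Oc1ccc(cc1)-c1c(O[Si](C)(C)C(C)(C)C)c(OCc2ccccc2)c(-c2ccc(O)cc2)c(OCc2ccccc2)c1OCc1ccccc1 | intermediate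
15 | 2',3',5'-tris(benzyloxy)-4,4'',6'-tris(tert-butyldimethylsilyloxy)-1,1':4',1''-terphenyl | CC(C)(C)[Si](C)(C)Oc1ccc(cc1)-c1c(O[Si](C)(C)C(C)(C)C)c(OCc2ccccc2)c(-c2ccc(O[Si](C)(C)C(C)(C)C)cc2)c(OCc2ccccc2)c1OCc1ccccc1 | intermediate
16 | (E)-but-2-en-1-ol | C/C=C/CO | starting material
17 | (2S,3S)-2,3-epoxybutan-1-ol | C[C@@H]1O[C@H]1CO | intermediate
18 | (2R,3S)-2,3-epoxybutanal | C[C@@H]1O[C@H]1C=O | intermediate
19 | methyl bis(2,2,2-trifluoroethyl)phosphonoacetate | COC(=O)CP(=O)(OCC(F)(F)F)OCC(F)(F)F | starting material
20 | methyl (2Z,4S,5S)-4,5-epoxyhex-2-enoate | C[C@@H]1O[C@H]1/C=C\C(=O)OC | intermediate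
21 | potassium (2Z,4S,5S)-4,5-epoxyhex-2-enoate | C[C@@H]1O[C@H]1/C=C\C(=O)[O-].[K+] | intermediate
22 | 4,4'',6'-tris(tert-butyldimethylsilyloxy)-[1,1':4',1''-terphenyl]-2',3',5'-triol | CC(C)(C)[Si](C)(C)Oc1ccc(cc1)-c1c(O[Si](C)(C)C(C)(C)C)c(O)c(-c2ccc(O[Si](C)(C)C(C)(C)C)cc2)c(O)c1O | intermediate
23 | (2Z,4S,5S)-4,5-epoxyhex-2-enoic 2,4,6-trichlorobenzoic anhydride (not isolated) | C[C@@H]1O[C@H]1/C=C\C(=O)OC(=O)c1c(Cl)cc(Cl)cc1Cl | intermediate
24 | 4,4'',6'-tris(tert-butyldimethylsilyloxy)-[1,1':4',1''-terphenyl]-2',3',5'-triyl tris[(2Z,4S,5S)-4,5-epoxyhex-2-enoate] | C[C@@H]1O[C@H]1/C=C\C(=O)Oc1c(OC(=O)/C=C\[C@@H]2O[C@H]2C)c(-c2ccc(O[Si](C)(C)C(C)(C)C)cc2)c(OC(=O)/C=C\[C@@H]2O[C@H]2C)c(O[Si](C)(C)C(C)(C)C)c1-c1ccc(O[Si](C)(C)C(C)(C)C)cc1 | intermediate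
25 | 4,4'',6'-trihydroxy-[1,1':4',1''-terphenyl]-2',3',5'-triyl tris[(2Z,4S,5S)-4,5-epoxyhex-2-enoate] | C[C@@H]1O[C@H]1/C=C\C(=O)Oc1c(OC(=O)/C=C\[C@@H]2O[C@H]2C)c(-c2ccc(O)cc2)c(OC(=O)/C=C\[C@@H]2O[C@H]2C)c(O)c1-c1ccc(O)cc1 | target

## Step count and risks

Total: 16 steps. Longest linear sequence: 12 steps (steps 1 to 9, then 14 to 16). The side-chain branch is 4 steps (steps 10 to 13).

**Step 7 (key step).** The most likely failure is a slow Michael addition at the crowded benzylic enamine carbon, especially on the arm next to the silyl ether. Methyl vinyl ketone then polymerises, the aldehyde self-condenses, or only one arm is annulated; a second addition at an already alkylated carbon is the other risk. The fallback separates the two bond formations. From 9, silylation (Me3SiCl, Et3N, NaI, MeCN) gives the bis(trimethylsilyl enol ether) F1. Mukaiyama–Michael addition of F1 to 10 (BF3·OEt2, CH2Cl2, −78 °C) gives the keto aldehyde 12, now isolated. Aldol condensation of 12 with pyrrolidinium acetate returns to the route at 13.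

**Step 15 (triacylation).** The Z-enoate may isomerise by reversible conjugate addition of DMAP to the activated acyl species. The third, most hindered hydroxyl may be acylated incompletely, and 22 may oxidise under basic conditions. Any minor enantiomer in 21 would also surface here as diastereomers. The fallback removes the geometry question until after ester formation. From 18, Ohira–Bestmann homologation gives (2S,3S)-2-ethynyl-3-methyloxirane F2. Lithiation (n-BuLi) and carboxylation with CO2 give (4S,5S)-4,5-epoxyhex-2-ynoic acid F3, which cannot lactonise. Carbodiimide coupling of F3 with 22 gives the tris(ynoate) F4. Semihydrogenation of F4 over Pd/CaCO3 poisoned with Pb(OAc)2, in the presence of quinoline, returns to the route at 24.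

**Step 8 (double dehydrogenation).** One of the two rings may stop at the enone stage, the electron-rich phenols may undergo oxidative coupling, or the silyl ether may be lost in warm acidic DMSO. The fallback is a stoichiometric two-stage sequence. From 13, kinetic enolisation and trapping (LiN(iPr)2, Me3SiCl, THF, −78 °C) give the bis(dienol silyl ether) F5. Saegusa–Ito oxidation of F5 with Pd(OAc)2 in MeCN gives the cross-conjugated dienones, which tautomerise to 14.

**Step 4 (monobenzylation).** The outcome is statistical, and over-alkylation to the fully benzylated ring removes material that cannot be recycled. The hydroquinone may also oxidise under base. The fallback changes the order so that the by-product is recyclable. From 6, TBSCl (1 equiv) and imidazole give 3,6-diallyl-2,5-bis(benzyloxy)-4-(tert-butyldimethylsilyloxy)phenol F6. The accompanying bis(silyl ether) F7 is returned to 6 with Bu4NF. Mitsunobu benzylation of F6 (BnOH, PPh3, DIAD), under neutral conditions, returns to the route at 8.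

**Step 6 (oxidative cleavage).** The arylacetaldehyde can enolise, and dihydroxylation of the enol would shorten the chain to an aryl aldehyde. Aldol self-condensation during isolation is the other risk. The fallback is a two-stage cleavage. From 8, dihydroxylation (OsO4 cat., N-methylmorpholine N-oxide) gives the bis(diol) F8, which can be purified and stored. Cleavage of F8 with NaIO4 on silica in CH2Cl2, immediately before step 7, returns to the route at 9.

## Further compounds

F1 | step 7 | {[2,3,5-tris(benzyloxy)-6-(tert-butyldimethylsilyloxy)-1,4-phenylene]bis(ethene-2,1-diyloxy)}bis(trimethylsilane) (E/Z mixture) | C[Si](C)(C)OC=Cc1c(O[Si](C)(C)C(C)(C)C)c(OCc2ccccc2)c(C=CO[Si](C)(C)C)c(OCc2ccccc2)c1OCc1ccccc1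
F2 | step 15 | (2S,3S)-2-ethynyl-3-methyloxirane | C[C@@H]1O[C@H]1C#C
F3 | step 15 | (4S,5S)-4,5-epoxyhex-2-ynoic acid | C[C@@H]1O[C@H]1C#CC(=O)O
F4 | step 15 | 4,4'',6'-tris(tert-butyldimethylsilyloxy)-[1,1':4',1''-terphenyl]-2',3',5'-triyl tris[(4S,5S)-4,5-epoxyhex-2-ynoate] | C[C@@H]1O[C@H]1C#CC(=O)Oc1c(OC(=O)C#C[C@@H]2O[C@H]2C)c(-c2ccc(O[Si](C)(C)C(C)(C)C)cc2)c(OC(=O)C#C[C@@H]2O[C@H]2C)c(O[Si](C)(C)C(C)(C)C)c1-c1ccc(O[Si](C)(C)C(C)(C)C)cc1
F5 | step 8 | {[2,3,5-tris(benzyloxy)-6-(tert-butyldimethylsilyloxy)-1,4-phenylene]bis(cyclohexa-1,5-diene-4,1-diyloxy)}bis(trimethylsilane) (stereoisomer mixture) | C[Si](C)(C)OC1=CCC(C=C1)c1c(O[Si](C)(C)C(C)(C)C)c(OCc2ccccc2)c(C2C=CC(O[Si](C)(C)C)=CC2)c(OCc2ccccc2)c1OCc1ccccc1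
F6 | step 4 | 3,6-diallyl-2,5-bis(benzyloxy)-4-(tert-butyldimethylsilyloxy)phenol | C=CCc1c(O)c(OCc2ccccc2)c(CC=C)c(O[Si](C)(C)C(C)(C)C)c1OCc1ccccc1
F7 | step 4 | [3,6-diallyl-2,5-bis(benzyloxy)-1,4-phenylene]bis(oxy)bis(tert-butyldimethylsilane) | C=CCc1c(O[Si](C)(C)C(C)(C)C)c(OCc2ccccc2)c(CC=C)c(O[Si](C)(C)C(C)(C)C)c1OCc1ccccc1
F8 | step 6 | 3,3'-[2,3,5-tris(benzyloxy)-6-(tert-butyldimethylsilyloxy)-1,4-phenylene]bis(propane-1,2-diol) (stereoisomer mixture) | OCC(O)Cc1c(O[Si](C)(C)C(C)(C)C)c(OCc2ccccc2)c(CC(O)CO)c(OCc2ccccc2)c1OCc1ccccc1
A1 | alternative 1 | methyl (2Z,4S,5S)-4,5-epoxyhex-2-enoate | C[C@@H]1O[C@H]1/C=C\C(=O)OC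
A2 | alternative 1 | (5S)-5-[(1R)-1-(methanesulfonyloxy)ethyl]furan-2(5H)-one | C[C@@H](OS(C)(=O)=O)[C@H]1OC(=O)C=C1
A3 | alternative 1 | D-glucono-1,5-lactone | OC[C@H]1OC(=O)[C@H](O)[C@@H](O)[C@@H]1O
A4 | alternative 2 | 2-(tert-butyldimethylsilyloxy)-4-methoxy-3-(4-methoxyphenyl)cyclobut-2-en-1-one | COC1C(=C(O[Si](C)(C)C(C)(C)C)C1=O)c1ccc(OC)cc1
A5 | alternative 2 | triisopropyl{[(4-methoxyphenyl)ethynyl]oxy}silane | COc1ccc(cc1)C#CO[Si](C(C)C)(C(C)C)C(C)C
A6 | alternative 2 | 6-(tert-butyldimethylsilyloxy)-4-methoxy-2,5-bis(4-methoxyphenyl)-3-(triisopropylsilyloxy)phenol | Oc1c(-c2ccc(OC)cc2)c(O[Si](C(C)C)(C(C)C)C(C)C)c(OC)c(-c2ccc(OC)cc2)c1O[Si](C)(C)C(C)(C)C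
A7 | alternative 3 | 4,4'',6'-tris(tert-butyldimethylsilyloxy)-[1,1':4',1''-terphenyl]-2',3',5'-triyl tris[(2Z,4E)-hexa-2,4-dienoate] | C/C=C/C=C\C(=O)Oc1c(OC(=O)/C=C\C=C\C)c(-c2ccc(O[Si](C)(C)C(C)(C)C)cc2)c(OC(=O)/C=C\C=C\C)c(O[Si](C)(C)C(C)(C)C)c1-c1ccc(O[Si](C)(C)C(C)(C)C)cc1
A8 | alternative 3 | 4,4'',6'-tris(tert-butyldimethylsilyloxy)-[1,1':4',1''-terphenyl]-2',3',5'-triyl tris[(2Z,4S,5S)-4,5-epoxyhex-2-enoate] | C[C@@H]1O[C@H]1/C=C\C(=O)Oc1c(OC(=O)/C=C\[C@@H]2O[C@H]2C)c(-c2ccc(O[Si](C)(C)C(C)(C)C)cc2)c(OC(=O)/C=C\[C@@H]2O[C@H]2C)c(O[Si](C)(C)C(C)(C)C)c1-c1ccc(O[Si](C)(C)C(C)(C)C)cc1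
A9 | alternative 3 | (2Z,4E)-hexa-2,4-dienoic acid | C/C=C/C=C\C(=O)O
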